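The C3–C4 oxirane is read as the C3=C4 bond of a 2‑methylcyclohex‑2‑enone and C6 as the β‑carbon of an enal (C1 acyloxy carbon, C2 carbonyl, C3 methyl carbon, C4, C5 methylene, C6 side‑chain carbon; C7 is the oxirane carbon on C6). The key step is an amine‑catalysed formal [3+3] annulation. C1 of a β‑keto ester (C1–C2–C3) adds to the iminium ion of an open‑chain enal (C6–C5–C4); acid then closes C3–C4 by aldol condensation and removes the ester group. Ring bonds C1–C6 and C3–C4 and the C6 stereocentre arise in one pot. C6 then relays C1–C4 by substrate control; a second amine catalyst sets C7.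

Key step: step 2

Remarks. Further locants: C14 (oxirane CH2 on C7), C8 (side‑chain carbonyl), C9=C10, C11 (carbinol); stereodescriptors in the names use these locants. Assumption: the cyclohexane is the only ring of the carbon skeleton; the two oxiranes are treated as oxidised C=C bonds and are introduced after it. The sense of induction in step 2 is assigned from the steric shielding model of the catalyst, not from a recalled result; in step 9 the catalyst enantiomer that furnishes 16 is the one used.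

Step 1
Reactants: 1 (4‑(benzyloxy)but‑1‑ene) and 2 ((E)‑but‑2‑enal)
Product: 3 (E)‑5‑(benzyloxy)pent‑2‑enal
Conditions: 2 (5 equiv), second‑generation Hoveyda–Grubbs catalyst RuCl2(H2IMes)(=CH‑C6H4‑2‑OiPr) (2 mol%), CH2Cl2, 40 °C
Reagents that add atoms: none
Why: Olefin cross‑metathesis of the terminal alkene with excess electron‑poor crotonaldehyde should give the conjugated enal as the E isomer under thermodynamic control, with loss of propene.

Step 2
Reactants: 3 and 4 (tert‑butyl 3‑oxopentanoate)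
Product: 7 (S)‑5‑[2‑(benzyloxy)ethyl]‑2‑methylcyclohex‑2‑en‑1‑one, via Michael adduct 5 (not isolated), via cyclised keto ester 6 (not isolated)
Conditions: (S)‑2‑{bis[3,5‑bis(trifluoromethyl)phenyl](trimethylsilyloxy)methyl}pyrrolidine (10 mol%), PhCO2H (10 mol%), PhMe, rt; then TsOH·H2O (20 mol%), PhMe, 80 °C
Reagents that add atoms: none
Why: The amine condenses with 3 to an E‑iminium ion, the enol of 4 adds through C1 to C6 (Michael addition) to give 5, and under acid the enol on the ethyl side attacks the C4 aldehyde through C3, water is lost to give the conjugated C3=C4 bond of 6, and the tert‑butyl ester is cleaved to a β‑keto acid that decarboxylates. The closest known reaction type is the diarylprolinol silyl ether‑catalysed Michael addition of β‑keto esters to enals followed by acid‑induced aldol condensation and decarboxylation to 5‑substituted cyclohex‑2‑enones. The one ring that closes is the carbocycle, by a 6‑(enolendo)‑exo‑trig aldol addition that forms C3–C4 after C1–C6 has been made in the Michael step. The only stereocentre that survives is C6, set by the catalyst: its diaryl(silyloxy)methyl group blocks one face of the iminium ion, so C1 adds to the open face and the S catalyst should give the spatial arrangement of C6 found in the target; the centre at C1 in 5 and 6 is erased on decarboxylation. The step needs 1,4‑ over 1,2‑addition, which iminium activation and the stabilised enol secure, and aldol closure through C3 and not C1, which is secured because closure through C1 would give a four‑membered ring. The benzyl ether and the non‑enolisable C6 centre should survive the acid stage.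

Step 3
Reactants: 7 and 8 (3‑methylbutanoyl chloride)
Product: 10 (1S,6S)‑6‑[2‑(benzyloxy)ethyl]‑3‑methyl‑2‑oxocyclohex‑3‑en‑1‑yl 3‑methylbutanoate, via lithium alkoxide 9 (not isolated)
Conditions: LDA (1.1 equiv), THF, −78 °C; 2‑(phenylsulfonyl)‑3‑phenyloxaziridine, −78 °C; then 8, −78 → 0 °C
Reagents that add atoms: 2‑(phenylsulfonyl)‑3‑phenyloxaziridine, O=S(=O)(c1ccccc1)N1OC1c1ccccc1
Why: Kinetic deprotonation at C1 gives the cross‑conjugated dienolate, the oxaziridine transfers oxygen to C1 from the face opposite the adjacent C6 side chain (enolate hydroxylation), which sets C1 trans to C6, and the lithium alkoxide is acylated in the same flask.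

Step 4
Reactants: 10
Product: 11 (1S,2S,6S)‑6‑[2‑(benzyloxy)ethyl]‑2‑hydroxy‑3‑methylcyclohex‑3‑en‑1‑yl 3‑methylbutanoate
Conditions: NaBH4, CeCl3·7H2O, MeOH, −78 °C
Reagents that add atoms: none
Why: Luche 1,2‑reduction by axial hydride delivery to the half‑chair with the C1 ester and C6 side chain equatorial should give the equatorial C2 hydroxyl, trans to the C1 ester and cis to the C6 side chain, without touching the ester.

Step 5
Reactants: 11
Product: 12 (1S,2R,3R,4S,6R)‑6‑[2‑(benzyloxy)ethyl]‑3,4‑epoxy‑2‑hydroxy‑3‑methylcyclohexyl 3‑methylbutanoate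
Conditions: VO(acac)2 (5 mol%), t‑BuOOH (decane), CH2Cl2, 0 °C → rt
Reagents that add atoms: tert‑butyl hydroperoxide, CC(C)(C)OO
Why: Vanadium‑catalysed hydroxyl‑directed epoxidation delivers oxygen to C3=C4 on the face of the C2 hydroxyl, so C3 and C4 are set with the oxirane cis to the C6 side chain and trans to the C1 ester, the face that a nucleophilic epoxidation of the enone would not reach.

Step 6
Reactants: 12
Product: 13 (1S,2R,3R,4S,6R)‑3,4‑epoxy‑2‑hydroxy‑6‑(2‑hydroxyethyl)‑3‑methylcyclohexyl 3‑methylbutanoate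
Conditions: H2 (1 atm), Pd/C (10%), EtOAc, rt
Reagents that add atoms: none
Why: Hydrogenolysis of the benzyl ether in a neutral solvent should free the primary alcohol; no C=C bond is left and the aliphatic oxirane and the ester are inert.

Step 7
Reactants: 13
Product: 14 (1S,3S,4S,6S)‑3,4‑epoxy‑3‑methyl‑2‑oxo‑6‑(2‑oxoethyl)cyclohexyl 3‑methylbutanoate
Conditions: (COCl)2, DMSO, CH2Cl2, −78 °C; Et3N, −78 → −20 °C
Reagents that add atoms: none
Why: Swern oxidation activates both hydroxyls before base is added, so the C2 ketone and C8 aldehyde form together and no hydroxy aldehyde remains to close a lactol; the temporary C2 centre is erased after having directed the oxirane.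

Step 8
Reactants: 14
Product: 15 (1S,3S,4S,6S)‑3,4‑epoxy‑3‑methyl‑2‑oxo‑6‑(3‑oxoprop‑1‑en‑2‑yl)cyclohexyl 3‑methylbutanoate
Conditions: 37% aq. HCHO, pyrrolidine (10 mol%), EtCO2H (10 mol%), i‑PrOH, 45 °C
Reagents that add atoms: formaldehyde, C=O
Why: Amine‑catalysed α‑methylenation of the α‑unbranched aldehyde (Mannich condensation through the enamine, then elimination of the amine) installs C14 on C7; the hindered C2 ketone has no α‑methylene group and should not react.

Step 9
Reactants: 15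
Product: 16 (1S,3S,4S,6R)‑3,4‑epoxy‑6‑[(2R)‑2‑formyloxiran‑2‑yl]‑3‑methyl‑2‑oxocyclohexyl 3‑methylbutanoate
Conditions: 2‑[diphenyl(methyldiphenylsilyloxy)methyl]pyrrolidine (10 mol%, enantiomer chosen for the C7 configuration of 16), 30% aq. H2O2, CH2Cl2, rt
Reagents that add atoms: hydrogen peroxide, OO
Why: Iminium/enamine‑catalysed epoxidation of an α‑substituted acrolein: H2O2 adds to C14 of the iminium ion and the enamine, with the bulky C6 substituent anti to nitrogen, closes the oxirane by attack of C7 on the peroxide oxygen from the face opposite the diphenyl(silyloxy)methyl group, so the chosen enantiomer of the amine should set C7 as R under catalyst control.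

Step 10
Reactants: 16 and 17 (3‑methyl‑3‑(trimethylsilyloxy)but‑1‑yne)
Product: 21 (1S,3S,4S,6R)‑3,4‑epoxy‑6‑{(2R)‑2‑[(E)‑1,4‑dihydroxy‑4‑methylpent‑2‑enyl]oxiran‑2‑yl}‑3‑methyl‑2‑oxocyclohexyl 3‑methylbutanoate (both C8 epimers), via alkenylzirconocene 18 (not isolated), via alkenylzinc 19 (not isolated), via silyl ether 20 (not isolated)
Conditions: 17, Cp2Zr(H)Cl, CH2Cl2, rt; Me2Zn (PhMe), −65 °C; 16, 0 °C; then citric acid, MeOH, 0 °C
Reagents that add atoms: none
Why: Syn hydrozirconation gives the E‑alkenylzirconocene, transmetalation to zinc gives an alkenylzinc that should add to the aldehyde and not to the hindered ketone, the ester or the oxiranes, and acid methanolysis removes the trimethylsilyl group; the C8 epimers converge in step 11.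

Step 11
Reactants: 21
Product: 22 target CNP0292003.1: (1S,3S,4S,6R)‑3,4‑epoxy‑6‑{(2R)‑2‑[(E)‑4‑hydroxy‑4‑methylpent‑2‑enoyl]oxiran‑2‑yl}‑3‑methyl‑2‑oxocyclohexyl 3‑methylbutanoate
Conditions: Dess–Martin periodinane, NaHCO3, CH2Cl2, 0 °C → rt
Reagents that add atoms: none
Why: Dess–Martin oxidation of the secondary allylic C8 alcohol under buffered conditions should give the E‑enone without touching the tertiary alcohol, the oxiranes or the epimerisable C1 centre.

Compound list
1 | 4‑(benzyloxy)but‑1‑ene | C=CCCOCc1ccccc1 | starting material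
2 | (E)‑but‑2‑enal | C/C=C/C=O | starting material
3 | (E)‑5‑(benzyloxy)pent‑2‑enal | O=C/C=C/CCOCc1ccccc1 | intermediate
4 | tert‑butyl 3‑oxopentanoate | CCC(=O)CC(=O)OC(C)(C)C | starting material
5 | tert‑butyl 2‑[(3R)‑1‑(benzyloxy)‑5‑oxopentan‑3‑yl]‑3‑oxopentanoate (both epimers at the keto ester carbon) | CCC(=O)C(C(=O)OC(C)(C)C)[C@H](CCOCc1ccccc1)CC=O | intermediate
6 | tert‑butyl (6S)‑6‑[2‑(benzyloxy)ethyl]‑3‑methyl‑2‑oxocyclohex‑3‑ene‑1‑carboxylate (both epimers at C1) | CC(C)(C)OC(=O)C1C(=O)C(C)=CC[C@H]1CCOCc1ccccc1 | intermediate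
7 | (S)‑5‑[2‑(benzyloxy)ethyl]‑2‑methylcyclohex‑2‑en‑1‑one | C1C(=O)C(C)=CC[C@H]1CCOCc1ccccc1 | intermediate
8 | 3‑methylbutanoyl chloride | CC(C)CC(=O)Cl | starting material
9 | lithium (1S,6S)‑6‑[2‑(benzyloxy)ethyl]‑3‑methyl‑2‑oxocyclohex‑3‑en‑1‑olate | [Li+].[O-][C@@H]1C(=O)C(C)=CC[C@H]1CCOCc1ccccc1 | intermediate
10 | (1S,6S)‑6‑[2‑(benzyloxy)ethyl]‑3‑methyl‑2‑oxocyclohex‑3‑en‑1‑yl 3‑methylbutanoate | CC(C)CC(=O)O[C@@H]1C(=O)C(C)=CC[C@H]1CCOCc1ccccc1 | intermediate
11 | (1S,2S,6S)‑6‑[2‑(benzyloxy)ethyl]‑2‑hydroxy‑3‑methylcyclohex‑3‑en‑1‑yl 3‑methylbutanoate | CC(C)CC(=O)O[C@@H]1[C@@H](O)C(C)=CC[C@H]1CCOCc1ccccc1 | intermediate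
12 | (1S,2R,3R,4S,6R)‑6‑[2‑(benzyloxy)ethyl]‑3,4‑epoxy‑2‑hydroxy‑3‑methylcyclohexyl 3‑methylbutanoate | CC(C)CC(=O)O[C@@H]1[C@@H](O)[C@@]2(C)O[C@H]2C[C@H]1CCOCc1ccccc1 | intermediate
13 | (1S,2R,3R,4S,6R)‑3,4‑epoxy‑2‑hydroxy‑6‑(2‑hydroxyethyl)‑3‑methylcyclohexyl 3‑methylbutanoate | CC(C)CC(=O)O[C@@H]1[C@@H](O)[C@@]2(C)O[C@H]2C[C@H]1CCO | intermediate
14 | (1S,3S,4S,6S)‑3,4‑epoxy‑3‑methyl‑2‑oxo‑6‑(2‑oxoethyl)cyclohexyl 3‑methylbutanoate | CC(C)CC(=O)O[C@@H]1C(=O)[C@@]2(C)O[C@H]2C[C@H]1CC=O | intermediate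
15 | (1S,3S,4S,6S)‑3,4‑epoxy‑3‑methyl‑2‑oxo‑6‑(3‑oxoprop‑1‑en‑2‑yl)cyclohexyl 3‑methylbutanoate | CC(C)CC(=O)O[C@@H]1C(=O)[C@@]2(C)O[C@H]2C[C@H]1C(=C)C=O | intermediate
16 | (1S,3S,4S,6R)‑3,4‑epoxy‑6‑[(2R)‑2‑formyloxiran‑2‑yl]‑3‑methyl‑2‑oxocyclohexyl 3‑methylbutanoate | CC(C)CC(=O)O[C@@H]1C(=O)[C@@]2(C)O[C@H]2C[C@H]1[C@]1(C=O)CO1 | intermediate
17 | 3‑methyl‑3‑(trimethylsilyloxy)but‑1‑yne | C#CC(C)(C)O[Si](C)(C)C | starting material
18 | chlorobis(cyclopentadienyl)[(E)‑3‑methyl‑3‑(trimethylsilyloxy)but‑1‑enyl]zirconium | C[Si](C)(C)OC(C)(C)/C=C/[Zr](Cl)(C1C=CC=C1)C1C=CC=C1 | intermediate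
19 | methyl[(E)‑3‑methyl‑3‑(trimethylsilyloxy)but‑1‑enyl]zinc | C[Zn]/C=C/C(C)(C)O[Si](C)(C)C | intermediate
20 | (1S,3S,4S,6R)‑3,4‑epoxy‑6‑{(2R)‑2‑[(E)‑1‑hydroxy‑4‑methyl‑4‑(trimethylsilyloxy)pent‑2‑enyl]oxiran‑2‑yl}‑3‑methyl‑2‑oxocyclohexyl 3‑methylbutanoate (both C8 epimers) | CC(C)CC(=O)O[C@@H]1C(=O)[C@@]2(C)O[C@H]2C[C@H]1[C@]1(C(O)/C=C/C(C)(C)O[Si](C)(C)C)CO1 | intermediate
21 | (1S,3S,4S,6R)‑3,4‑epoxy‑6‑{(2R)‑2‑[(E)‑1,4‑dihydroxy‑4‑methylpent‑2‑enyl]oxiran‑2‑yl}‑3‑methyl‑2‑oxocyclohexyl 3‑methylbutanoate (both C8 epimers) | CC(C)CC(=O)O[C@@H]1C(=O)[C@@]2(C)O[C@H]2C[C@H]1[C@]1(C(O)/C=C/C(C)(C)O)CO1 | intermediate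
22 | CNP0292003.1, (1S,3S,4S,6R)‑3,4‑epoxy‑6‑{(2R)‑2‑[(E)‑4‑hydroxy‑4‑methylpent‑2‑enoyl]oxiran‑2‑yl}‑3‑methyl‑2‑oxocyclohexyl 3‑methylbutanoate | CC(C)CC(=O)O[C@@H]1C(=O)[C@@]2(C)O[C@H]2C[C@H]1[C@]1(C(=O)/C=C/C(C)(C)O)CO1 | target

Total step count: 11. Longest linear sequence: 11 steps (1 → 22); 4, 8 and 17 are bought.

Steps most likely to fail

Step 9. Facial selectivity in the oxirane closure may be poor because the resident C6 centre can oppose the catalyst, and iminium formation with this hindered α‑branched acrolein may be slow, so that the acrolein oligomerises. The fallback sets C7 by reagent control on an allylic alcohol. It sets out from 15: LiAlH(OtBu)3 (THF, −78 °C) should reduce the aldehyde 1,2 in the presence of the hindered ketone to the 2‑substituted allylic alcohol F1. Sharpless asymmetric epoxidation (Ti(OiPr)4, L‑(+)‑diethyl tartrate, t‑BuOOH, 4 Å MS, CH2Cl2, −20 °C) should give the (7S)‑epoxy alcohol F2, and Dess–Martin oxidation comes back to the route at 16.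

Step 2. Enolisation on the ethyl side may be slow in the acid stage, so that retro‑Michael cleavage or intermolecular condensation of the aldehyde competes with ring closure. The fallback brings in the C3 methyl group after the annulation. It sets out from 3: the same amine catalyst with tert‑butyl 3‑oxobutanoate should give the Michael adduct F3, which under TsOH (PhMe, 80 °C) closes through the methyl ketone to the keto ester F4 and loses isobutene and CO2 to give the enone F5. α‑Iodination (I2, pyridine, CH2Cl2) gives the iodo enone F6, and Stille methylation (Me4Sn, PdCl2(PhCN)2, AsPh3, CuI, NMP) comes back to the route at 7.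

Step 3. Oxygen transfer to the dienolate may show poor facial selectivity at C1, γ‑deprotonation may compete, and acylation of the hindered alkoxide may be incomplete. The fallback replaces the enolate chemistry by an oxidative α′‑acyloxylation. It sets out from 7: Mn(OAc)3·2H2O with excess 3‑methylbutanoic acid (benzene, reflux) should introduce the ester at C1 directly, and brief treatment with catalytic DBU equilibrates C1 to the trans (diequatorial) ester, which comes back to the route at 10; no new compound lies on its way (F0).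

Further compounds
F1 | step 9 | (1S,3S,4S,6S)‑3,4‑epoxy‑6‑(3‑hydroxyprop‑1‑en‑2‑yl)‑3‑methyl‑2‑oxocyclohexyl 3‑methylbutanoate | CC(C)CC(=O)O[C@@H]1C(=O)[C@@]2(C)O[C@H]2C[C@H]1C(=C)CO
F2 | step 9 | (1S,3S,4S,6R)‑3,4‑epoxy‑6‑[(2S)‑2‑(hydroxymethyl)oxiran‑2‑yl]‑3‑methyl‑2‑oxocyclohexyl 3‑methylbutanoate | CC(C)CC(=O)O[C@@H]1C(=O)[C@@]2(C)O[C@H]2C[C@H]1[C@]1(CO)CO1
F3 | step 2 | tert‑butyl (3R)‑2‑acetyl‑3‑[2‑(benzyloxy)ethyl]‑5‑oxopentanoate (both epimers at C2) | CC(=O)C(C(=O)OC(C)(C)C)[C@H](CCOCc1ccccc1)CC=O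
F4 | step 2 | tert‑butyl (6S)‑6‑[2‑(benzyloxy)ethyl]‑2‑oxocyclohex‑3‑ene‑1‑carboxylate (both epimers at C1) | CC(C)(C)OC(=O)C1C(=O)C=CC[C@H]1CCOCc1ccccc1
F5 | step 2 | (S)‑5‑[2‑(benzyloxy)ethyl]cyclohex‑2‑en‑1‑one | C1C(=O)C=CC[C@H]1CCOCc1ccccc1
F6 | step 2 | (S)‑5‑[2‑(benzyloxy)ethyl]‑2‑iodocyclohex‑2‑en‑1‑one | C1C(=O)C(I)=CC[C@H]1CCOCc1ccccc1
F0 | step 3 | none | none
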